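The north run, followed to 5.00 h, has the same recipe as the flask I was asked about, so I read its time scales in order, fastest first.

common to all: substrate 0.10 M (fed, over 40 min)

|  | coupling partner | remark | time |
|---|---|---|---|
| north | 1.3 equiv | the very flask that is asked about, followed so far; the fed solution adds 0.20 times the starting volume |  |
| flask | 1.30 equiv | the fed solution adds 0.20 times the starting volume | 12 h |

north run (percent of the substrate charged)

| time / h | substrate / % | target / % |
|---|---|---|
| 0.417 | 60.8 | 0 |
| 1.33 | 91.7 | 0 |
| 2.00 | 91.4 | 0.9 |
| 3.00 | 85.8 | 2.5 |
| 5.00 | 85.2 | 3.1 |

(readings scatter by 1 percentage point)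

* amount of substrate in percent of the substrate charged, at 80 min, 4.0 h, 8.0 h and 12 h

- charges are per starting volume, the dose included; the dosed solution carries all of it
- what was read earlier has a scatter of 1 percentage point, one standard deviation
- percentages count the whole charge, also what has not yet gone in

First came the dose, over in 40 min. At 0.417 h the substrate read 60.8% against 62.6% fed, short by 1.8 percentage points, with a scatter of 1 point.

Next, substrate fell from 91.7% at 1.33 h to 85.8% at 3.00 h, and a gap stood: a share of the charge that read as neither substrate nor target. I put that gap at 11.7% at 3.00 h and 11.7% at 5.00 h. Two readings that agree within their scatter cannot show a halt, so as a working guess of my own I took substrate and the unseen share to stand in a steady ratio.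

Last came a slow drain, seen in target, which rose from 0.9% at 2.00 h to 3.1% at 5.00 h:

λ = (3.1% − 0.9%) / 3.00 h / 96.9% = 0.00757 h⁻¹

I call λ the drain constant, the fraction of all that is not yet target which becomes target each hour. It is a pseudo-first-order constant, and a rough one, since each reading carries 1 point against a rise of 2.2 points. Its half-life, 91.6 h, is longer than the whole north run. On that guess, substrate falls at the same fractional rate, and the rate integrates to:

substrate(t) = 85.2% × exp[−λ(t − 5.00 h)]

At 80 min I kept the reading, 91.7%. The line gave me 85.8% at 4.0 h, 83.3% at 8.0 h and 80.8% at 12 h.

The forecast said 91.3%, 86%, 84.2% and 83.5%, in the words “The loss is clearly levelling off”, and its last value stood above mine.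

The flask gave 92.4%, 85.2%, 80.7% and 77.0%.

    substrate + coupling partner ⇌ intermediate (K = 1.70 L mol⁻¹, k = 0.990 L mol⁻¹ h⁻¹)
    intermediate ⇌ target + released group (K = 0.140 M, k = 0.0750 h⁻¹)
    intermediate → side product (k = 0.0340 h⁻¹)
    coupling partner + target → over-reaction product (k = 0.0360 L mol⁻¹ h⁻¹)

My 80.8% stood 3.8 points above the flask at 12 h, and the flask was still draining. Carried to 120 h, the line gives 35.7%, where the flask held 42.5%. The drain half-life of 91.6 h is longer than the 5.4 h of the forward step alone. Substrate stayed high because intermediate went back to substrate and coupling partner and because the time was short. That return ran at 75% of the forward turnover; taken away, it left 40.8% at 12 h, while with it kept, ten times the time brought substrate to 42.5%.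

All runs stem from a simulated flask with constants of no real substance, noise included.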